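**Plan**

- Retrosynthesis cuts, in order: the two O–CH3 bonds at C5 and C8; the C4a–C5 bond of ring A (6π closure of a dienylketene that comes from opening a cyclobutenone); the C8–C8a bond (addition of a metalated pyranone to a cyclobutenedione carbonyl); and the O1–C8a and C2–C3 bonds of the pyranone.
- Forward: ring C is made first with ring B already on C2, the four-membered ring is attached at the future C8a, ring A arises last by ring expansion, and a double O-methylation ends the route.
- Enabling feature: ring A carries oxygen on C5 and C8 (para to each other), methoxy on C7 and hydrogen on C6. These are the atoms C1–C4 of a 4-hydroxy-3-methoxycyclobut-2-enone once its ketene carbon bonds to C4a.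
- Stereochemistry: the target is achiral; the one stereocenter met on the way (the carbinol carbon of the cyclobutenone) is formed racemic and becomes sp2 in the ring expansion.

Key step: step 5

Assumption: the β-diketone of step 1 is written as the diketo tautomer although it should exist mainly as an enol, and the hydroquinone of step 5 is handled under argon throughout.

**Route**

Step 1
Reactants: 1 (E)-4-methoxybut-3-en-2-one; 2 2,3,4-trimethoxybenzoyl chloride
Product: 4 (E)-5-methoxy-1-(2,3,4-trimethoxyphenyl)pent-4-ene-1,3-dione, via lithium enolate 3 (not isolated)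
Conditions: 1 (2.1 equiv), LiN(SiMe3)2 (2.1 equiv), THF, −78 °C; then 2 (1.0 equiv), −78 °C; 1 M HCl
Reagents that add atoms: none
Why: Claisen-type C-acylation of the kinetic lithium enolate of a methyl ketone by an aroyl chloride at −78 °C, where the second equivalent of enolate deprotonates the more acidic β-diketone as it forms and so prevents double acylation, while the methoxyvinyl group stays untouched.

Step 2
Reactants: 4 (E)-5-methoxy-1-(2,3,4-trimethoxyphenyl)pent-4-ene-1,3-dione
Product: 5 2-(2,3,4-trimethoxyphenyl)-4H-pyran-4-one
Conditions: CF3CO2H (0.2 equiv), toluene, 25 °C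
Reagents that add atoms: none
Why: Acid-catalysed cyclocondensation in which the enol oxygen of the aryl ketone adds 6-endo to the β-methoxyenone (oxa-Michael addition) and methanol is eliminated, the standard closure of 5-alkoxypent-4-ene-1,3-diones to 4-pyranones, which leaves C6 unsubstituted for the metalation.

Step 3
Reactants: 6 dimethyl squarate (3,4-dimethoxycyclobut-3-ene-1,2-dione)
Product: 8 3-methoxycyclobut-3-ene-1,2-dione, via hydride adduct 7 (not isolated)
Conditions: LiAlH(O-t-Bu)3 (1.0 equiv), THF, −78 °C to −20 °C; 2 M HCl work-up; crude 7 in CH2Cl2, conc. aq. HCl, 25 °C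
Reagents that add atoms: water, O (the carbinol oxygen leaves as water and the new carbonyl oxygen is taken from the aqueous acid)
Why: 1,2-Reduction of one squarate carbonyl by a bulky, mild aluminium hydride stops at the hydroxycyclobutenone, and acid then ionises the allylic carbinol to a methoxy-stabilised cyclobutenyl cation that is hydrated at the distal methoxy-bearing carbon and loses methanol, the established conversion of squarate adducts into 3-alkoxycyclobutene-1,2-diones.

Step 4
Reactants: 5 2-(2,3,4-trimethoxyphenyl)-4H-pyran-4-one; 8 3-methoxycyclobut-3-ene-1,2-dione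
Product: 10 4-hydroxy-3-methoxy-4-[4-oxo-6-(2,3,4-trimethoxyphenyl)-4H-pyran-2-yl]cyclobut-2-en-1-one (racemic), via 6-lithiopyranone 9 (not isolated)
Conditions: lithium 2,2,6,6-tetramethylpiperidide (1.1 equiv, from 2,2,6,6-tetramethylpiperidine and n-BuLi), THF, −78 °C, 15 min; then 8 (1.2 equiv), −78 °C; sat. aq. NH4Cl at −78 °C
Reagents that add atoms: none
Why: Deprotonative lithiation by a hindered, non-adding lithium amide should occur at the pyranone C–H next to the ring oxygen, the most acidic ring position as in the C2 lithiation of chromones, 4-quinolones and β-alkoxyacrylates, and the vinyllithium then undergoes 1,2-addition to the ketone carbonyl of 8 (the one flanked by the methoxy-bearing carbon) rather than to its vinylogous-ester carbonyl, the usual regiochemistry of organolithium additions to 3-alkoxycyclobutenediones; the carbinol stereocenter forms racemic and is erased in step 5.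

Step 5
Reactants: 10 4-hydroxy-3-methoxy-4-[4-oxo-6-(2,3,4-trimethoxyphenyl)-4H-pyran-2-yl]cyclobut-2-en-1-one (racemic)
Product: 13 5,8-dihydroxy-7-methoxy-2-(2,3,4-trimethoxyphenyl)-4H-chromen-4-one, via dienylketene 11 (not isolated), via ring-closed dienone 12 (not isolated)
Conditions: p-xylene (degassed, 0.02 M), argon, 138 °C
Reagents that add atoms: none
Why: Thermal conrotatory 4π opening of the cyclobutenone cleaves its C1–C4 bond and, by the usual torquoselectivity, turns the donor hydroxyl outward and the pyranonyl group inward, giving the (Z)-dienylketene 11. A thermal disrotatory 6π electrocyclization then joins the electrophilic ketene carbon to pyranone C5 (the future C4a), the nucleophilic α-carbon of the vinylogous ester, and closes the six-membered carbocycle, ring A, as dienone 12. Enolization of the doubly activated C4a–H aromatises 12 to hydroquinone 13, so the step is an isomerisation with no by-product. The closest known reaction is the Moore rearrangement of 4-aryl-, 4-heteroaryl- and 4-alkenyl-4-hydroxycyclobutenones to hydroquinones, and the pyranonyl group is a cyclic β-oxyalkenyl member of that family, though untested itself. No stereocenter remains, since the carbinol carbon of 10 becomes sp2 and C4a of 12 is lost on tautomerization. The step needs outward rotation of OH, secured by its donor character, and closure at carbon rather than capture of the ketene by oxygen, secured by the trans placement of OH and by C5 being the only carbon next to the point of attachment; the placement of OMe on C7 and H on C6 was already fixed by the regiochemistry of step 4.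

Step 6
Reactants: 13 5,8-dihydroxy-7-methoxy-2-(2,3,4-trimethoxyphenyl)-4H-chromen-4-one
Product: 15 2',3',4',5,7,8-hexamethoxyflavone, via 8-O-methyl ether 14 (not isolated)
Conditions: Me2SO4 (excess), K2CO3, acetone (degassed), reflux, argon
Reagents that add atoms: dimethyl sulfate, COS(=O)(=O)OC
Why: Williamson-type O-methylation of both phenoxides by dimethyl sulfate, the classical permethylation of hydroxyflavones, in which the free 8-hydroxyl reacts first to give 14 and the hydrogen-bonded 5-hydroxyl follows with excess reagent at reflux, while exclusion of air keeps the hydroquinone from oxidising before it is capped.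

**Compound list**

1 | (E)-4-methoxybut-3-en-2-one | CO/C=C/C(C)=O | starting material
2 | 2,3,4-trimethoxybenzoyl chloride | COc1ccc(C(=O)Cl)c(OC)c1OC | starting material
3 | lithium (E)-4-methoxybuta-1,3-dien-2-olate | C=C(O[Li])/C=C/OC | intermediate (not isolated)
4 | (E)-5-methoxy-1-(2,3,4-trimethoxyphenyl)pent-4-ene-1,3-dione | CO/C=C/C(=O)CC(=O)c1ccc(OC)c(OC)c1OC | intermediate
5 | 2-(2,3,4-trimethoxyphenyl)-4H-pyran-4-one | COc1ccc(-c2cc(=O)cco2)c(OC)c1OC | intermediate
6 | dimethyl squarate (3,4-dimethoxycyclobut-3-ene-1,2-dione) | COC1=C(OC)C(=O)C1=O | starting material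
7 | 4-hydroxy-2,3-dimethoxycyclobut-2-en-1-one (racemic) | COC1=C(OC)C(=O)C1O | intermediate (not isolated)
8 | 3-methoxycyclobut-3-ene-1,2-dione | COC1=CC(=O)C1=O | intermediate
9 | 6-lithio-2-(2,3,4-trimethoxyphenyl)-4H-pyran-4-one | [Li]c1cc(=O)cc(-c2ccc(OC)c(OC)c2OC)o1 | intermediate (not isolated)
10 | 4-hydroxy-3-methoxy-4-[4-oxo-6-(2,3,4-trimethoxyphenyl)-4H-pyran-2-yl]cyclobut-2-en-1-one (racemic) | COC1=CC(=O)C1(O)c1cc(=O)cc(-c2ccc(OC)c(OC)c2OC)o1 | intermediate
11 | (Z)-4-hydroxy-3-methoxy-4-[4-oxo-6-(2,3,4-trimethoxyphenyl)-4H-pyran-2-yl]buta-1,3-dien-1-one | O=C=C/C(OC)=C(/O)c1cc(=O)cc(-c2ccc(OC)c(OC)c2OC)o1 | intermediate (not isolated)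
12 | 8-hydroxy-7-methoxy-2-(2,3,4-trimethoxyphenyl)-4aH-chromene-4,5-dione (racemic) | COc1ccc(C2=CC(=O)C3C(=O)C=C(OC)C(O)=C3O2)c(OC)c1OC | intermediate (not isolated)
13 | 5,8-dihydroxy-7-methoxy-2-(2,3,4-trimethoxyphenyl)-4H-chromen-4-one | COc1ccc(-c2cc(=O)c3c(O)cc(OC)c(O)c3o2)c(OC)c1OC | intermediate
14 | 5-hydroxy-7,8-dimethoxy-2-(2,3,4-trimethoxyphenyl)-4H-chromen-4-one | COc1ccc(-c2cc(=O)c3c(O)cc(OC)c(OC)c3o2)c(OC)c1OC | intermediate (not isolated)
15 | 2',3',4',5,7,8-hexamethoxyflavone | COc1ccc(-c2cc(=O)c3c(OC)cc(OC)c(OC)c3o2)c(OC)c1OC | target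

**Count**

Total steps: 6. Longest linear sequence: 5 steps (steps 1, 2, 4, 5, 6); step 3 is a one-step side branch that joins at step 4.

**Steps most likely to fail**

Step 4. The amide may deprotonate next to the carbonyl (C3 or C5) and so trigger ring opening of the pyranone. The lithiated pyranone may also add to unreacted 5, or attack the vinylogous-ester carbonyl of 8. The fallback sets out from 5 and comes back at 10; it generates the nucleophile by halogen–magnesium exchange instead of deprotonation with a lithium amide. Pyranone 5 would be zincated at 25 °C in THF with a TMP-zinc amide (TMPZnCl·LiCl), the type of base that zincates the corresponding C–H of chromones under thermodynamic control, to give the stable [4-oxo-6-(2,3,4-trimethoxyphenyl)-4H-pyran-2-yl]zinc chloride F1. Iodine would convert this into 2-iodo-6-(2,3,4-trimethoxyphenyl)-4H-pyran-4-one F2, which is purified and its regiochemistry confirmed. Iodine–magnesium exchange with i-PrMgCl·LiCl in THF at −78 °C should then give [4-oxo-6-(2,3,4-trimethoxyphenyl)-4H-pyran-2-yl]magnesium chloride F3 in the absence of any amide base. Addition of 8 at −78 °C and an NH4Cl quench would deliver 10.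

Step 5. Ring closure of the dienylketene onto the electron-poor, weakly aromatic pyranone may be slower than ketene dimerisation. Partial inward rotation of the hydroxyl may lead to lactonisation, and the hydroquinone may oxidise during isolation. The fallback sets out from 2 and comes back at 15; ring A is bought with its oxygens in place and ring C is closed last. Purchased 1-(2-hydroxy-3,4,6-trimethoxyphenyl)ethanone F4 would be acylated with 2 in pyridine to 2-acetyl-3,5,6-trimethoxyphenyl 2,3,4-trimethoxybenzoate F5. Baker–Venkataraman rearrangement (KOH, pyridine, 50 °C) should give 1-(2-hydroxy-3,4,6-trimethoxyphenyl)-3-(2,3,4-trimethoxyphenyl)propane-1,3-dione F6. Cyclodehydration (H2SO4, AcOH, 100 °C) would then give 15 directly.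

Step 6. The deprotonated hydroquinone may be oxidised to the 5,8-quinone by traces of oxygen, and the hydrogen-bonded 5-hydroxyl may methylate so slowly that mixtures result. The fallback sets out from 5 and 8 and comes back at 14; the C8 oxygen is methylated before ring A exists, so no free hydroquinone is ever formed. The lithiation and addition of step 4 would be repeated, but the lithium alkoxide would be trapped at −78 °C with methyl triflate instead of being protonated. This should give 3,4-dimethoxy-4-[4-oxo-6-(2,3,4-trimethoxyphenyl)-4H-pyran-2-yl]cyclobut-2-en-1-one F7 (racemic). Heating F7 in p-xylene at 138 °C should open it, with the methoxy group turning outward, to (Z)-3,4-dimethoxy-4-[4-oxo-6-(2,3,4-trimethoxyphenyl)-4H-pyran-2-yl]buta-1,3-dien-1-one F8. This would close to 7,8-dimethoxy-2-(2,3,4-trimethoxyphenyl)-4aH-chromene-4,5-dione F9 (racemic), and enolization gives the air-stable monophenol 14. Its single chelated hydroxyl is then methylated as in step 6.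

**Further compounds**

F1 | step 4 | [4-oxo-6-(2,3,4-trimethoxyphenyl)-4H-pyran-2-yl]zinc chloride | COc1ccc(-c2cc(=O)cc([Zn]Cl)o2)c(OC)c1OC
F2 | step 4 | 2-iodo-6-(2,3,4-trimethoxyphenyl)-4H-pyran-4-one | COc1ccc(-c2cc(=O)cc(I)o2)c(OC)c1OC
F3 | step 4 | [4-oxo-6-(2,3,4-trimethoxyphenyl)-4H-pyran-2-yl]magnesium chloride | COc1ccc(-c2cc(=O)cc([Mg]Cl)o2)c(OC)c1OC
F4 | step 5 | 1-(2-hydroxy-3,4,6-trimethoxyphenyl)ethanone | CC(=O)c1c(O)c(OC)c(OC)cc1OC
F5 | step 5 | 2-acetyl-3,5,6-trimethoxyphenyl 2,3,4-trimethoxybenzoate | CC(=O)c1c(OC(=O)c2ccc(OC)c(OC)c2OC)c(OC)c(OC)cc1OC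
F6 | step 5 | 1-(2-hydroxy-3,4,6-trimethoxyphenyl)-3-(2,3,4-trimethoxyphenyl)propane-1,3-dione | COc1ccc(C(=O)CC(=O)c2c(O)c(OC)c(OC)cc2OC)c(OC)c1OC
F7 | step 6 | 3,4-dimethoxy-4-[4-oxo-6-(2,3,4-trimethoxyphenyl)-4H-pyran-2-yl]cyclobut-2-en-1-one (racemic) | COC1=CC(=O)C1(OC)c1cc(=O)cc(-c2ccc(OC)c(OC)c2OC)o1
F8 | step 6 | (Z)-3,4-dimethoxy-4-[4-oxo-6-(2,3,4-trimethoxyphenyl)-4H-pyran-2-yl]buta-1,3-dien-1-one | O=C=C/C(OC)=C(/OC)c1cc(=O)cc(-c2ccc(OC)c(OC)c2OC)o1
F9 | step 6 | 7,8-dimethoxy-2-(2,3,4-trimethoxyphenyl)-4aH-chromene-4,5-dione (racemic) | COc1ccc(C2=CC(=O)C3C(=O)C=C(OC)C(OC)=C3O2)c(OC)c1OC
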